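Substrate is conserved: whatever substrate is consumed leaves by the partner step or by the second-reagent step, side product B apart. Both proposed steps are first order in substrate, so [substrate] cancels from their ratio. At any moment, then, the rate of forming side product A over the rate of forming intermediate equals a constant times [second reagent]/[partner].

| flask | substrate | partner | second reagent | temperature | remark | time |
|---|---|---|---|---|---|---|
| Thursday's | 0.10 M | 0.11 M | 0.15 M | 55 °C | run made earlier |  |
| Saturday's | 0.14 M | 0.11 M | 0.15 M | 66 °C | run made earlier |  |
| Tuesday's | 0.22 M | 0.11 M | 0.15 M | 55 °C | run made earlier |  |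
| Monday's | 0.10 M | 0.11 M | 0.075 M | 66 °C | run made earlier |  |
| winter | 0.10 M | 0.110 M | 0.150 M |  | everything together at the start at 40 °C, warmed to 60 °C at 40 h | 2.5 d |
| dusk | 0.10 M | 0.110 M | 0.150 M | 60 °C | everything together at the start | 2.5 d |
| summer | 0.10 M | 0.110 M | 0.150 M (fed, over 40 h) | 60 °C | all else is in the flask from the start; the feed brings no volume worth counting | 2.5 d |
| midnight | 0.10 M (fed, over 40 h) | 0.110 M | 0.150 M |  | the addition at 40 °C, then warmed to 60 °C; the feed brings no volume worth counting | 2.5 d |
| autumn | 0.10 M (fed, over 4.0 h) | 0.110 M | 0.150 M | 60 °C | all else is in the flask from the start; the feed brings no volume worth counting | 2.5 d |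

Thursday's run (percent of the substrate charged)

| time / h | side product A / % | target / % |
|---|---|---|
| 5.00 | 24.1 | 0 |
| 12.0 | 36.2 | 0.7 |
| 25.0 | 44.2 | 2.5 |
| 40.0 | 48.6 | 5.1 |

Saturday's run (percent of the substrate charged)

| time / d | side product A / % | target / % |
|---|---|---|
| 0.417 | 44.0 | 1.9 |
| 1.04 | 54.2 | 6.3 |
| 2.08 | 53.8 | 11.4 |
| 3.00 | 54.7 | 13.5 |

Tuesday's run (percent of the substrate charged)

| time / d | side product A / % | target / % |
|---|---|---|
| 0.833 | 39.8 | 0 |
| 1.67 | 47.3 | 0.3 |
| 2.50 | 49.8 | 1.2 |
| 3.00 | 51.4 | 3.8 |

Monday's run (percent of the substrate charged)

| time / d | side product A / % | target / % |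
|---|---|---|
| 0.833 | 32.9 | 2.9 |
| 1.67 | 37.9 | 6.9 |
| 2.50 | 39.7 | 10.4 |
| 3.00 | 37.9 | 9.6 |

(readings scatter by 1 percentage point)

- percentages count the substrate that a species holds: one side product B counts as two
- steps that have been proposed: substrate + partner -> intermediate; second reagent + intermediate -> target; substrate + second reagent -> side product A; 2 partner -> self-condensation product; substrate + target -> side product B

* the flask that comes out highest in amount of side product A, in percent of the substrate charged; "all alike" if 1.5 percentage points covers them all (winter / dusk / summer / midnight / autumn / all alike)
* amount of side product A at the end, in percent of the substrate charged, winter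
* amount of side product A at the end, in percent of the substrate charged, dusk
* amount of side product A at the end, in percent of the substrate charged, summer
* amount of side product A at the end, in percent of the substrate charged, midnight
* amount of side product A at the end, in percent of the substrate charged, autumn

What does a whole run show? Thursday's last reading has 48.6% in side product A at a charged ratio of 1.36. If we count the rest of the substrate as gone to the partner, the odds are 0.946, and dividing by the ratio gives 0.693. We call this reading, taken at 55 °C, the split constant, an apparent selectivity factor: the whole-run odds of side product A per unit of charged [second reagent]/[partner]. It has the drift of both concentrations inside it, so it is not the constant of the rate ratio.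

What then does feeding the second reagent do? In summer the mean [second reagent] over the feed is about half the charge if little of it is spent. With the split constant as read at 55 °C, the odds fall to 0.473, and we reckon a share of 32.1%.

What does feeding the substrate do? Self-condensation takes two partner and no substrate, and among the proposed steps the second reagent has no such step of its own. While substrate is still being fed, partner can go that way, so we expect autumn slightly above dusk. Dusk has the charges of Thursday's run at a higher temperature, and we expect it near Thursday's reading.

The forecast gave 48.5% for winter, 52% for dusk, 30% for summer, 48.5% for midnight and 52% for autumn. It named dusk as highest, with the words “Dusk and autumn effectively tie”. There we differ, since we put autumn first.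

    substrate + partner → intermediate (k = 0.0219 M⁻¹ min⁻¹, Ea = 62.0 kJ mol⁻¹)
    second reagent + intermediate → target (k = 7.68 × 10⁻⁴ M⁻¹ min⁻¹, Ea = 98.0 kJ mol⁻¹)
    substrate + second reagent → side product A (k = 0.0118 M⁻¹ min⁻¹, Ea = 74.0 kJ mol⁻¹)
    2 partner → self-condensation product (k = 0.00458 M⁻¹ min⁻¹, Ea = 73.0 kJ mol⁻¹)
    substrate + target → side product B (k = 6.80 × 10⁻⁴ M⁻¹ min⁻¹, Ea = 96.0 kJ mol⁻¹)
    (constants at 60 °C)

The flasks give 45.2% for winter, 50.9% for dusk, 30.2% for summer, 49.6% for midnight and 53.5% for autumn, so autumn is highest. Autumn and dusk share their charges and temperature, so we hold them against each other: divided by the split constant, the end odds give 1.66 for autumn, more than the 1.50 for dusk. Autumn ends with 0.0235 M of self-condensation product against 0.0217 M in dusk. For a flask like summer with 0.044 M of partner, scaling summer's odds by the partner charges gives 1.08, a share of 52.0%, and that flask stands at 59.2%.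

The numbers in the tables were generated by integration with made-up constants; the scatter is artificial.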